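The flavanone is cut across ring C at C2–C3 and C4–C4a. A chiral confined Brønsted acid ionises a symmetrical diaryl acetal of 2,6-dimethoxybenzaldehyde; ethyl vinyl ether then adds to the O1=C2 oxocarbenium ion and the new C4 cation is caught by C4a, so one operation closes ring C and sets C2. The step exploits the cation-stabilising 2,6-dimethoxyphenyl group on C2 and the fact that C4a is the only free carbon ortho to O1 on ring A, activated by the oxygens on C5, C7 and C8a. The precursor carries the future 5-hydroxyl as a benzyl ether, so the end game (DDQ, then hydrogenolysis) avoids acid and base.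

Key step: step 7

Remark: in the ring A phenol, C1–O becomes O1, the C2 and C3 methoxyls become the 8- and 7-methoxyls, the C5 oxygen becomes the 5-oxygen and C6 becomes C4a. The (2S,4S) chroman drawn for the key step is the 2,4-cis isomer; a 4-epimer, if formed, converges in the oxidation that follows.

Assumption: the sense of induction of the chiral acid cannot be predicted with certainty. The two enantiomers of the catalyst are equally accessible; the one that delivers 2S is used.

Step 1
Reactants: 1 3-hydroxy-4,5-dimethoxybenzaldehyde
Product: 2 3,4-dimethoxy-5-[(triisopropylsilyl)oxy]benzaldehyde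
Conditions: TIPSCl, imidazole, DMF, rt
Reagents that add atoms: chlorotriisopropylsilane CC(C)[Si](Cl)(C(C)C)C(C)C
Why: Silyl ether formation on the only free phenol masks the oxygen that will become O1 with an electron-releasing group that tolerates peracid and carbonate and is later removed by fluoride.

Step 2
Reactants: 2 3,4-dimethoxy-5-[(triisopropylsilyl)oxy]benzaldehyde
Product: 4 3,4-dimethoxy-5-[(triisopropylsilyl)oxy]phenol, via aryl formate 3 (not isolated)
Conditions: mCPBA, CH2Cl2, 0 °C → rt; aq. NaHCO3/Na2S2O3 wash; then Et3N (cat.), MeOH, rt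
Reagents that add atoms: 3-chloroperoxybenzoic acid OOC(=O)c1cccc(Cl)c1
Why: Baeyer–Villiger oxidation (Dakin-type) of an electron-rich benzaldehyde, in which the trioxygenated aryl group migrates in preference to hydrogen, gives the aryl formate, whose methanolysis under trace base is much faster than any attack on the hindered silyl ether.

Step 3
Reactants: 4 3,4-dimethoxy-5-[(triisopropylsilyl)oxy]phenol
Product: 5 [5-(benzyloxy)-2,3-dimethoxyphenoxy]triisopropylsilane
Conditions: BnBr, K2CO3, acetone, 50 °C
Reagents that add atoms: benzyl bromide BrCc1ccccc1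
Why: Williamson ether synthesis on the free phenol installs the benzyl group on the oxygen that ends as the 5-hydroxyl, the triisopropylsilyl ether being stable to K2CO3 in acetone.

Step 4
Reactants: 5 [5-(benzyloxy)-2,3-dimethoxyphenoxy]triisopropylsilane
Product: 6 5-(benzyloxy)-2,3-dimethoxyphenol
Conditions: TBAF, AcOH, THF, 0 °C → rt (argon)
Reagents that add atoms: none
Why: Fluoride-induced desilylation, driven by the Si–F bond and buffered with acetic acid so that the electron-rich phenoxide is not exposed to air, frees the ring A phenol without touching the benzyl or methyl ethers.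

Step 5
Reactants: 7 2,6-dimethoxybenzaldehyde
Product: 8 2-(dichloromethyl)-1,3-dimethoxybenzene
Conditions: SOCl2, DMF (cat.), CH2Cl2, 0 °C → 40 °C; evaporate, use crude
Reagents that add atoms: thionyl chloride O=S(Cl)Cl
Why: Deoxygenative gem-dichlorination of an aromatic aldehyde by SOCl2 under Vilsmeier-type catalysis by DMF gives the benzal chloride, which is used crude because it is moisture-sensitive.

Step 6
Reactants: 6 5-(benzyloxy)-2,3-dimethoxyphenol (2.05 equiv), 8 2-(dichloromethyl)-1,3-dimethoxybenzene
Product: 9 2-{bis[5-(benzyloxy)-2,3-dimethoxyphenoxy]methyl}-1,3-dimethoxybenzene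
Conditions: NaH, THF, 0 °C; then 8, 15-crown-5 (cat.), 0 °C → rt; chromatography on Et3N-deactivated silica
Reagents that add atoms: none
Why: Twofold Williamson-type O-alkylation of the sodium phenoxide by the benzal chloride is the classical diaryl acetal synthesis, and because it runs under base the electron-rich ring A never meets an acid-generated benzylic cation that could alkylate it at carbon.

Step 7
Reactants: 9 2-{bis[5-(benzyloxy)-2,3-dimethoxyphenoxy]methyl}-1,3-dimethoxybenzene, 10 ethyl vinyl ether
Product: 13 (2S,4S)-5-(benzyloxy)-4-ethoxy-7,8-dimethoxy-2-(2,6-dimethoxyphenyl)chromane, via O-aryl oxocarbenium ion 11 (not isolated), via C4 oxocarbenium ion 12 (not isolated)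
Conditions: IDPi acid (N-triflyl imidodiphosphorimidate on two 3,3'-diaryl-BINOL units, 5 mol %; the enantiomer that gives 2S), 10 (3 equiv, slow addition), 5 Å MS, toluene/CH2Cl2, −78 °C; Et3N quench
Reagents that add atoms: none
Why: Proposed new method: because both acetal oxygens of 9 carry the same aryl group, acid-induced loss of phenol 6 can lead to a single cation, the O-aryl oxocarbenium ion 11, which stays paired with the chiral imidodiphosphorimidate anion; 10 adds to C2 of 11 (C2–C3) to give the more electrophilic secondary oxocarbenium ion 12, which C4a attacks (C4–C4a), and loss of the ring proton returns the acid. The closest known reactions are the racemic, Lewis acid-promoted oxa-Povarov annulation of aryl oxocarbenium ions with alkenes and chiral-counteranion-controlled additions of enol ethers to oxocarbenium ions. Ring C closes by an intramolecular Friedel–Crafts alkylation that is 6-exo-trig at the oxocarbenium carbon C4, with the C4a–C8a bond of ring A inside the new ring. C2 is set in the first C–C bond formation by the confined anion, which leaves one face of planar 11 open to the vinyl ether (catalyst control), whereas C4 is set by the chair-like closure (cis expected, substrate control) and is erased in step 8. The step needs face selectivity at C2, closure at the ortho carbon faster than chain growth of 10, and no re-ionisation of the C2–O1 bond of 13; these rest on the tight ion pair at −78 °C, on C4a being the only unsubstituted carbon ortho to O1 and carrying the activation of the oxygens on C5, C7 and C8a, and on 13 being less basic and more hindered toward the confined acid than the acetal 9.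

Step 8
Reactants: 13 (2S,4S)-5-(benzyloxy)-4-ethoxy-7,8-dimethoxy-2-(2,6-dimethoxyphenyl)chromane
Product: 14 (2S)-5-(benzyloxy)-7,8-dimethoxy-2-(2,6-dimethoxyphenyl)chroman-4-one
Conditions: DDQ (1.5 equiv), CH2Cl2/pH 7 phosphate buffer (10:1), 0 °C
Reagents that add atoms: water O
Why: Benzylic oxidation by hydride abstraction with DDQ, established for C4 of flavans bearing an oxygenated ring A: the C4–H bond, activated by the ethoxy oxygen and by the ortho and para oxygens of ring A, is removed, water adds to the cation and ethanol is lost to give the aryl ketone, while C2, which is not benzylic to ring A, keeps its configuration.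

Step 9
Reactants: 14 (2S)-5-(benzyloxy)-7,8-dimethoxy-2-(2,6-dimethoxyphenyl)chroman-4-one
Product: 15 (2S)-5-hydroxy-7,8-dimethoxy-2-(2,6-dimethoxyphenyl)chroman-4-one
Conditions: H2 (1 atm), 10% Pd/C, EtOAc, rt
Reagents that add atoms: none
Why: Hydrogenolysis of the primary benzyl aryl ether over Pd/C under neutral conditions frees the chelated 5-hydroxyl without the acid or base that could open ring C to the chalcone and racemise C2; the hindered secondary C2–O1 bond and the aryl ketone react far more slowly, so the reaction is stopped at full conversion.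

Compound list
1 | 3-hydroxy-4,5-dimethoxybenzaldehyde (5-hydroxy-3,4-dimethoxybenzaldehyde) | COc1cc(C=O)cc(O)c1OC | starting material
2 | 3,4-dimethoxy-5-[(triisopropylsilyl)oxy]benzaldehyde | COc1cc(C=O)cc(O[Si](C(C)C)(C(C)C)C(C)C)c1OC | intermediate
3 | 3,4-dimethoxy-5-[(triisopropylsilyl)oxy]phenyl formate | COc1cc(OC=O)cc(O[Si](C(C)C)(C(C)C)C(C)C)c1OC | intermediate
4 | 3,4-dimethoxy-5-[(triisopropylsilyl)oxy]phenol | COc1cc(O)cc(O[Si](C(C)C)(C(C)C)C(C)C)c1OC | intermediate
5 | [5-(benzyloxy)-2,3-dimethoxyphenoxy]triisopropylsilane | COc1cc(OCc2ccccc2)cc(O[Si](C(C)C)(C(C)C)C(C)C)c1OC | intermediate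
6 | 5-(benzyloxy)-2,3-dimethoxyphenol | COc1cc(OCc2ccccc2)cc(O)c1OC | intermediate
7 | 2,6-dimethoxybenzaldehyde | COc1cccc(OC)c1C=O | starting material
8 | 2-(dichloromethyl)-1,3-dimethoxybenzene | COc1cccc(OC)c1C(Cl)Cl | intermediate
9 | 2-{bis[5-(benzyloxy)-2,3-dimethoxyphenoxy]methyl}-1,3-dimethoxybenzene | COc1cccc(OC)c1C(Oc1cc(OCc2ccccc2)cc(OC)c1OC)Oc1cc(OCc2ccccc2)cc(OC)c1OC | intermediate
10 | ethyl vinyl ether | C=COCC | starting material
11 | [5-(benzyloxy)-2,3-dimethoxyphenyl][(2,6-dimethoxyphenyl)methylidene]oxonium (O-aryl oxocarbenium ion, paired with the catalyst anion) | COc1cccc(OC)c1C=[O+]c1cc(OCc2ccccc2)cc(OC)c1OC | intermediate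
12 | {(3S)-3-[5-(benzyloxy)-2,3-dimethoxyphenoxy]-3-(2,6-dimethoxyphenyl)propylidene}(ethyl)oxonium (C4 oxocarbenium ion, paired with the catalyst anion) | CC[O+]=CC[C@H](Oc1cc(OCc2ccccc2)cc(OC)c1OC)c1c(OC)cccc1OC | intermediate
13 | (2S,4S)-5-(benzyloxy)-4-ethoxy-7,8-dimethoxy-2-(2,6-dimethoxyphenyl)chromane (2,4-cis) | COc1cc(OCc3ccccc3)c2c(c1OC)O[C@H](c1c(OC)cccc1OC)C[C@@H]2OCC | intermediate
14 | (2S)-5-(benzyloxy)-7,8-dimethoxy-2-(2,6-dimethoxyphenyl)chroman-4-one | COc1cc(OCc3ccccc3)c2c(c1OC)O[C@H](c1c(OC)cccc1OC)CC2=O | intermediate
15 | (2S)-5-hydroxy-7,8-dimethoxy-2-(2,6-dimethoxyphenyl)chroman-4-one, (2S)-5-hydroxy-7,8,2',6'-tetramethoxyflavanone | COc1cc(O)c2c(c1OC)O[C@H](c1c(OC)cccc1OC)CC2=O | target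

Total step count: 9. Longest linear sequence: 8 steps (1 → 2 → 4 → 5 → 6 → 9 → 13 → 14 → 15); step 5 is the one-step side branch from 7.

Steps most likely to fail

Step 7. The chiral anion may discriminate the two faces of C2 poorly, and the acid may re-ionise the C2–O1 bond of the product and so erode the enantiomeric purity. The vinyl ether may also undergo cationic chain growth, and the liberated phenol may be alkylated at carbon. The phenol 6 that is released should otherwise be recovered and returned to step 6. The fallback uses known chemistry only and sets out from 6, with 7 as partner. Ortho-acetylation of 6 (Ac2O, BF3·OEt2, Friedel–Crafts acylation through Fries rearrangement of the aryl acetate, directed to C6 by the boron chelate) should give 1-[6-(benzyloxy)-2-hydroxy-3,4-dimethoxyphenyl]ethan-1-one F1. Claisen–Schmidt condensation with 7 (KOH, EtOH, rt) should give the chalcone (E)-1-[6-(benzyloxy)-2-hydroxy-3,4-dimethoxyphenyl]-3-(2,6-dimethoxyphenyl)prop-2-en-1-one F2. Intramolecular oxa-Michael ring closure (NaOAc, EtOH, reflux) should give racemic 5-(benzyloxy)-7,8-dimethoxy-2-(2,6-dimethoxyphenyl)chroman-4-one F3. Preparative HPLC on an amylose tris(3,5-dimethylphenylcarbamate) chiral phase then separates the enantiomers, and the fallback comes back to the route at 14; steps 5 to 8 are then not needed.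

Step 6. The ambident phenoxide may be alkylated at carbon, the labile gem-dichloride may ionise or hydrolyse before both displacements are complete, and the acid-sensitive acetal may be lost during purification. The fallback sets out from 7 and replaces the irreversible alkylation by an equilibrium exchange. Acetalisation with HC(OMe)3 and TsOH (cat.) in MeOH should give 2-(dimethoxymethyl)-1,3-dimethoxybenzene F4. Transacetalisation with 6 (2.2 equiv) under PPTS (cat.) in refluxing toluene, with the condensate passed through 5 Å MS to remove methanol, comes back to the route at 9.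

Step 8. Hydride abstraction may occur at C2 in competition with C4, the flavanone may be over-oxidised to the flavone, and the benzyl ether may be lost oxidatively. The fallback sets out from 13 and separates solvolysis from oxidation. Exchange of the 4-ethoxy group for hydroxyl through the C4 cation (PPTS, THF/H2O, rt) should give (2S)-5-(benzyloxy)-7,8-dimethoxy-2-(2,6-dimethoxyphenyl)chroman-4-ol F5 as a mixture at C4. Dess–Martin oxidation (NaHCO3, CH2Cl2, rt) then comes back to the route at 14.

Further compounds
F1 | step 7 | 1-[6-(benzyloxy)-2-hydroxy-3,4-dimethoxyphenyl]ethan-1-one | CC(=O)c1c(O)c(OC)c(OC)cc1OCc1ccccc1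
F2 | step 7 | (E)-1-[6-(benzyloxy)-2-hydroxy-3,4-dimethoxyphenyl]-3-(2,6-dimethoxyphenyl)prop-2-en-1-one | COc1cccc(OC)c1/C=C/C(=O)c1c(O)c(OC)c(OC)cc1OCc1ccccc1
F3 | step 7 | racemic 5-(benzyloxy)-7,8-dimethoxy-2-(2,6-dimethoxyphenyl)chroman-4-one | COc1cc(OCc3ccccc3)c2c(c1OC)OC(c1c(OC)cccc1OC)CC2=O
F4 | step 6 | 2-(dimethoxymethyl)-1,3-dimethoxybenzene | COc1cccc(OC)c1C(OC)OC
F5 | step 8 | (2S)-5-(benzyloxy)-7,8-dimethoxy-2-(2,6-dimethoxyphenyl)chroman-4-ol (both C4 epimers) | COc1cc(OCc3ccccc3)c2c(c1OC)O[C@H](c1c(OC)cccc1OC)CC2O
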